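**Assumption:** the target has no stereocentre and no stereogenic double bond, so there is no enantiomer to control. Step 1 gives 3 as an E/Z mixture (E major); the list shows the E isomer, and every alkene geometry is erased in step 3.

**Retrosynthetic overview**
1. Target 6 comes from one global hydrogenation of the doubly unsaturated enol ester 5.
2. Key step: the O–C bond of 5 is made by Ru-vinylidene anti-Markovnikov addition of acid 3 to phenylacetylene 4, not by condensing an acid with 2-phenylethanol.
3. The odd C21 acid 3 comes from cross-metathesis of undec-10-enoic acid 1 with dodec-1-ene 2 (C11 + C12 − C2).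
4. No ring is formed; the phenyl ring arrives intact in 4.

**Route**

Step 1
Reactants: 1 undec-10-enoic acid; 2 dodec-1-ene (4 equiv)
Product: 3 (E)-heneicos-10-enoic acid
Conditions: Grubbs II (2 mol%), 1,4-benzoquinone (10 mol%), CH2Cl2, 40 °C, Ar sweep; silica chromatography
Reagents that add atoms: none
Why: Olefin cross-metathesis of two terminal alkenes is driven by loss of ethene, the excess of 2 pushes the statistics towards the cross product, benzoquinone suppresses Ru–H chain-walking, the free acid is tolerated, and the E/Z ratio of the new C10=C11 bond does not matter because step 3 saturates it.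

Step 2
Reactants: 3 (E)-heneicos-10-enoic acid; 4 ethynylbenzene (1.3 equiv)
Product: 5 (Z)-2-phenylethenyl (E)-heneicos-10-enoate
Conditions: [(p-cymene)RuCl2]2 (1 mol%), P(4-ClC6H4)3 (2 mol%), DMAP (4 mol%), toluene, 60 °C
Reagents that add atoms: none
Why: Ru-catalysed anti-Markovnikov addition of a carboxylic acid to a terminal alkyne proceeds through a Ru-vinylidene whose electrophilic α-carbon takes the carboxylate, so oxygen ends on the terminal carbon and the (Z)-enol ester forms, while the remote chain alkene is a spectator.

Step 3
Reactants: 5 (Z)-2-phenylethenyl (E)-heneicos-10-enoate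
Product: 6 2-phenylethyl heneicosanoate
Conditions: H2 (1 atm), 5% Pd/C, EtOAc, rt
Reagents that add atoms: none
Why: Heterogeneous catalytic hydrogenation saturates both the chain alkene and the styryl enol-ester C=C while the arene and ester carbonyl are inert at 1 atm, and the product C–O bond is homobenzylic and so resists hydrogenolysis; no stereocentre is created.

**Compound list**
1 | undec-10-enoic acid | C=CCCCCCCCCC(=O)O | starting material
2 | dodec-1-ene | C=CCCCCCCCCCC | starting material
3 | (E)-heneicos-10-enoic acid | CCCCCCCCCC/C=C/CCCCCCCCC(=O)O | intermediate
4 | ethynylbenzene (phenylacetylene) | C#Cc1ccccc1 | starting material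
5 | (Z)-2-phenylethenyl (E)-heneicos-10-enoate | CCCCCCCCCC/C=C/CCCCCCCCC(=O)O/C=C\c1ccccc1 | intermediate
6 | 2-phenylethyl heneicosanoate | CCCCCCCCCCCCCCCCCCCCC(=O)OCCc1ccccc1 | target

**Total step count:** 3
**Longest linear sequence:** 3 steps (1 → 3 → 5 → 6)

**Steps most likely to fail, with fallbacks**

Step 2 (most at risk). Any leakage to the Markovnikov 1-phenylvinyl ester would become the isomeric 1-phenylethyl ester after step 3 and be hard to remove; phenylacetylene can also dimerise to enynes. The fallback sets out from 3 and comes back to the route at 6. It abandons the vinylidene chemistry and makes the O–CH2 bond by SN2: 3 is converted to its caesium carboxylate with Cs2CO3 in DMF and alkylated with (2-bromoethyl)benzene at 40 °C to give 2-phenylethyl (E)-heneicos-10-enoate F1. The single chain alkene of this compound is then hydrogenated (H2, Pd/C, EtOAc) to give 6.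

Step 1. The metathesis is statistical, and any Ru–H isomerisation followed by secondary metathesis gives C20 and C22 homologues that cannot be separated from the C21 acid. The fallback sets out from 1 and comes back to the route at 6. It builds the chain by sp3–sp3 coupling instead: radical anti-Markovnikov hydrobromination of 1 (HBr, dibenzoyl peroxide, toluene, 0 °C) gives 11-bromoundecanoic acid F2. Treating this with decylmagnesium bromide (2.5 equiv, the first equivalent forming the magnesium carboxylate) and catalytic Li2CuCl4 in THF at −20 °C gives heneicosanoic acid F3 of exact chain length. Under the conditions of step 2 this acid adds to 4 to give (Z)-2-phenylethenyl heneicosanoate F4, which is hydrogenated as in step 3 to 6.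

Step 3. On Pd the enol-ester C–O bond can be hydrogenolysed before the C=C is saturated, giving heneicosanoic acid and ethylbenzene. The fallback sets out from 5 and comes back to the route at 6. It replaces surface catalysis by metal-free diimide transfer reduction, which cannot cleave C–O bonds: 5 is treated with excess 2-nitrobenzenesulfonyl hydrazide and Et3N in CH2Cl2 at rt, added in portions until both alkenes are consumed. It makes no new compound, F0.

**Further compounds**
F1 | step 2 | 2-phenylethyl (E)-heneicos-10-enoate | CCCCCCCCCC/C=C/CCCCCCCCC(=O)OCCc1ccccc1
F2 | step 1 | 11-bromoundecanoic acid | OC(=O)CCCCCCCCCCBr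
F3 | step 1 | heneicosanoic acid | CCCCCCCCCCCCCCCCCCCCC(=O)O
F4 | step 1 | (Z)-2-phenylethenyl heneicosanoate | CCCCCCCCCCCCCCCCCCCCC(=O)O/C=C\c1ccccc1
F0 | step 3 | none | none
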